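Retrosynthesis: rings A and D (the oxepanes; A carries the free OH) are opened at their O–CMe2 bonds (7-endo epoxide openings by the ring-fusion hydroxyls). The two tertiary acetoxy carbons go back to ring ketones, and each cyclohexane (B fused to A, C fused to D) is cut at two bonds, CH2–CH2 and C(quaternary)–CH, into a methyl ketone and the C5 epoxy vinyl sulfone 5.
Enabling feature: in ring B the CH–O fusion carbon lies between the quaternary carbon and a CH2, and the carbinol carbon lies para to it, between the other CH2 and the bridge-bearing CH. A ketone at the carbinol carbon makes both its neighbours nucleophilic; the fusion oxygen can arrive as an epoxide whose CH2 end and whose vinylogous carbon (β-carbon of a vinyl sulfone) are both electrophilic, so one [3+3] event closes the ring.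
Forward: ring B from oct-7-en-2-one and 5; Wacker unmasking of a second methyl ketone; ring C by the same annulation; both side chains by double prenylation at the sulfone carbons; double epoxidation; ring D closes first, ring A last.
Stereochemistry: the epoxide carbon of 5 (set by hydrolytic kinetic resolution) is relayed to the quaternary centre in each annulation. The rings then direct the two carbinol carbons, which are epimeric in the target: equatorial MeCeCl2 attack in ring B, equatorial epoxidation then hydride opening in ring C. The two oxepane CH–O centres come from Shi epoxidation.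
Differentiation of the halves: the ring-B fusion hydroxyl stays silylated, so ring D is closed and acetylated before ring A is closed, which releases the one free hydroxyl.

Key step: step 4

Remark: oct-7-en-2-one (6) is taken as purchasable. Ring positions are called b1–b6 (ring B: b1 carbinol/ketone carbon, b2 bridge-bearing CH, b3 quaternary C–CH3, b4 CH–O) and c1–c6 (ring C, same order).

Step 1
Reactants: 1 but-3-en-2-one
Product: 2 rac-1-(oxiran-2-yl)ethan-1-one
Conditions: 30% H2O2, NaOH (cat.), H2O–MeOH, 0 °C
Reagents that add atoms: hydrogen peroxide, OO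
Why: Weitz–Scheffer nucleophilic epoxidation of the enone should give the racemic epoxy ketone, whose stereocentre is resolved in step 3.

Step 2
Reactants: 2 rac-1-(oxiran-2-yl)ethan-1-one; 3 diethyl [(phenylsulfonyl)methyl]phosphonate
Product: 4 rac-(E)-2-[1-(phenylsulfonyl)prop-1-en-2-yl]oxirane
Conditions: NaH, THF, 0 → 25 °C; the minor Z isomer is removed by chromatography
Reagents that add atoms: none
Why: Horner–Wadsworth–Emmons olefination of the methyl ketone should favour the E isomer (sulfonyl trans to the larger oxiranyl group), and the stabilised anion should leave the epoxide untouched.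

Step 3
Reactants: 4 rac-(E)-2-[1-(phenylsulfonyl)prop-1-en-2-yl]oxirane
Product: 5 (R,E)-2-[1-(phenylsulfonyl)prop-1-en-2-yl]oxirane
Conditions: (R,R)-Co(salen)(OAc) (0.5 mol%; salen = N,N′-bis(3,5-di-tert-butylsalicylidene)cyclohexane-1,2-diamine dianion), H2O (0.55 equiv), THF, 0 → 25 °C
Reagents that add atoms: none
Why: Jacobsen hydrolytic kinetic resolution of a terminal epoxide should hydrolyse the S enantiomer and leave 5 (antipode of catalyst chosen by analogy with simple monosubstituted oxiranes), fixing the one stereocentre from which both ring-fusion pairs are relayed.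

Step 4
Reactants: 6 oct-7-en-2-one; 5 (R,E)-2-[1-(phenylsulfonyl)prop-1-en-2-yl]oxirane
Product: 9 (2S,3S,4S)-4-hydroxy-3-methyl-2-(pent-4-en-1-yl)-3-[(phenylsulfonyl)methyl]cyclohexan-1-one, via lithium enolate 7 (not isolated), via ring-opened lithium alkoxide 8 (not isolated)
Conditions: LDA, THF, −78 °C; 5, LiClO4, −78 → 25 °C; then t-BuOK (0.1 equiv), 25 °C; H2O
Reagents that add atoms: none
Why: Proposed new method: the kinetic lithium enolate 7 opens the LiClO4-activated epoxide of 5 at its CH2 terminus (first bond, CH2–CH2); the liberated alkoxide 8, a stronger base than a ketone enolate in THF, relays the charge to the other α-carbon, whose enolate adds to the β,β-disubstituted vinyl sulfone (second bond, CH–C quaternary), and proton transfer from the α-sulfonyl carbanion to the more stable enolate makes the closure effectively irreversible. The closest known reaction types are the Lewis-acid-assisted opening of terminal epoxides by lithium ketone enolates, the base-mediated intramolecular Michael addition of ketone enolates to vinyl sulfones, and the [3+3] α,α′-annulation of ketones with 2-(halomethyl)acrylates or nitroallyl esters. Ring B closes in the 6-(enolendo)-exo-trig mode through a chair in which the C–O bond of the resident stereocentre (b4, retained from 5) is equatorial and antiperiplanar to the forming bond (Felkin–Anh, with the two anionic sites far apart) while its C–H eclipses the vinyl sulfone (minimal allylic 1,3-strain), so the nucleophile enters anti to oxygen and the quaternary centre b3 gets methyl axial, trans to the b4 hydrogen. The b2 centre, α to the ketone, is set under thermodynamic control with the chain equatorial. The step needs enolate regioselectivity (kinetic deprotonation of CH3 first; afterwards only the CH2-side enolate can close a six-membered ring), epoxide regioselectivity (the unhindered CH2; the electron-poor alkene disfavours allylic attack) and chemoselectivity against intermolecular Michael addition (the β-carbon is fully substituted).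

Step 5
Reactants: 9 (2S,3S,4S)-4-hydroxy-3-methyl-2-(pent-4-en-1-yl)-3-[(phenylsulfonyl)methyl]cyclohexan-1-one
Product: 10 (2S,3S,4S)-4-[(tert-butyldimethylsilyl)oxy]-3-methyl-2-(pent-4-en-1-yl)-3-[(phenylsulfonyl)methyl]cyclohexan-1-one
Conditions: TBSOTf, 2,6-lutidine, CH2Cl2, −78 °C
Reagents that add atoms: tert-butyldimethylsilyl triflate, CC(C)(C)[Si](C)(C)OS(=O)(=O)C(F)(F)F
Why: Silylation of the hindered secondary alcohol with a silyl triflate should be faster than enol silylation at −78 °C and keeps the b4 oxygen dormant until the last step.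

Step 6
Reactants: 10 (2S,3S,4S)-4-[(tert-butyldimethylsilyl)oxy]-3-methyl-2-(pent-4-en-1-yl)-3-[(phenylsulfonyl)methyl]cyclohexan-1-one
Product: 11 (1R,2S,3S,4S)-4-[(tert-butyldimethylsilyl)oxy]-1,3-dimethyl-2-(pent-4-en-1-yl)-3-[(phenylsulfonyl)methyl]cyclohexan-1-ol
Conditions: MeLi, CeCl3, THF, −78 °C
Reagents that add atoms: methylcerium dichloride (made from MeLi and CeCl3), C[Ce](Cl)Cl
Why: Imamoto organocerium 1,2-addition to the enolisable, hindered ketone should occur from the equatorial side because the axial b3 methyl blocks the axial trajectory, giving b1 with CH3 equatorial and OH axial.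

Step 7
Reactants: 11 (1R,2S,3S,4S)-4-[(tert-butyldimethylsilyl)oxy]-1,3-dimethyl-2-(pent-4-en-1-yl)-3-[(phenylsulfonyl)methyl]cyclohexan-1-ol
Product: 12 (1R,2S,3S,4S)-4-[(tert-butyldimethylsilyl)oxy]-1,3-dimethyl-2-(4-oxopentyl)-3-[(phenylsulfonyl)methyl]cyclohexan-1-ol
Conditions: PdCl2 (10 mol%), CuCl, O2 (1 atm), DMF–H2O, 25 °C
Reagents that add atoms: water, O
Why: Tsuji–Wacker oxidation of the terminal alkene should give the methyl ketone with Markovnikov selectivity, the tertiary alcohol and silyl ether being inert.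

Step 8
Reactants: 12 (1R,2S,3S,4S)-4-[(tert-butyldimethylsilyl)oxy]-1,3-dimethyl-2-(4-oxopentyl)-3-[(phenylsulfonyl)methyl]cyclohexan-1-ol; 5 (R,E)-2-[1-(phenylsulfonyl)prop-1-en-2-yl]oxirane
Product: 15 ring-B/ring-C keto diol (ring B as in 12; its b2 chain is now 2-[(1S,2S,3S)-3-hydroxy-2-methyl-6-oxo-2-[(phenylsulfonyl)methyl]cyclohexyl]ethyl), via dilithium alkoxide enolate 13 (not isolated), via ring-opened dilithium dialkoxide 14 (not isolated)
Conditions: LDA (2.1 equiv), THF, −78 °C; 5, LiClO4, −78 → 25 °C; then t-BuOK (0.1 equiv), 25 °C; H2O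
Reagents that add atoms: none
Why: Proposed new method: the same domino as in step 4 (enolate opening of the epoxide CH2, alkoxide-relayed enolisation, 6-exo-trig Michael addition to the vinyl sulfone; closest known types are Lewis-acid-assisted enolate–epoxide opening, intramolecular ketone-to-vinyl-sulfone Michael addition and [3+3] α,α′-annulation) should build ring C with c3 and c4 controlled by the stereocentre of 5 and c2 equatorial by equilibration, the b1 alkoxide being a spectator.

Step 9
Reactants: 15 ring-B/ring-C keto diol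
Product: 16 methylene compound (15 with the c1 C=O replaced by C=CH2)
Conditions: Ph3PCH3Br, KHMDS, THF, 0 → 40 °C
Reagents that add atoms: methylenetriphenylphosphorane, C=P(c1ccccc1)(c1ccccc1)c1ccccc1
Why: Wittig methylenation with an excess of the non-stabilised ylide should convert the hindered ketone, c2 staying equatorial as the thermodynamic epimer.

Step 10
Reactants: 16 methylene compound
Product: 17 spiro-epoxide (oxirane on c1 with its oxygen equatorial, anti to the axial c3 methyl)
Conditions: mCPBA, NaHCO3, CH2Cl2, 0 °C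
Reagents that add atoms: 3-chloroperbenzoic acid, OOC(=O)c1cccc(Cl)c1
Why: Prilezhaev epoxidation of the only alkene should come from the equatorial side, because the axial c3 methyl shields the axial face of the exocyclic methylene, as in labdane-type 8(17)-enes.

Step 11
Reactants: 17 spiro-epoxide
Product: 18 triol bis-sulfone (c1: CH3 axial and OH equatorial; b1: CH3 equatorial and OH axial; b4 OTBS; c4 OH)
Conditions: LiEt3BH, THF, 0 °C
Reagents that add atoms: none
Why: Hydride opening of the 1,1-disubstituted epoxide at its CH2 should leave the c1 oxygen where the epoxidation placed it, giving the c1 epimer opposite to b1, while the sulfones and the silyl ether are inert.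

Step 12
Reactants: 18 triol bis-sulfone; 19 1-bromo-3-methylbut-2-ene (prenyl bromide)
Product: 20 bis-prenylated bis-sulfone (both CH2SO2Ph groups now CH(SO2Ph)CH2CH=C(CH3)2; epimers at these two carbons)
Conditions: n-BuLi (5.2 equiv), THF–DMPU, −78 °C; 19 (2.2 equiv), −78 → −30 °C
Reagents that add atoms: none
Why: Julia-type alkylation of the two α-sulfonyl carbanions (formed after the three hydroxyls are deprotonated) with a reactive allylic bromide should be much faster than O-alkylation of the hindered lithium alkoxides, and the new sulfonyl-bearing centres are removed in step 13.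

Step 13
Reactants: 20 bis-prenylated bis-sulfone
Product: 21 diene triol (b3 and c3 each carry an axial CH3 and a 4-methylpent-3-en-1-yl chain)
Conditions: Na(Hg), Na2HPO4, MeOH–THF, −20 °C
Reagents that add atoms: none
Why: Buffered sodium amalgam reductive desulfonylation of the two homoallylic alkyl phenyl sulfones should proceed without alkene migration or loss of the silyl ether.

Step 14
Reactants: 21 diene triol
Product: 23 ring-D oxepane (rings C and D complete, trans-fused, ring D as O–C(CH3)2–CH(OH); ring B still carries OTBS at b4 and the epoxy chain at b3), via bis-epoxide 22 (not isolated)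
Conditions: L-fructose-derived Shi ketone (1,2:4,5-di-O-isopropylidene-β-L-erythro-2,3-hexodiulo-2,6-pyranose, 30 mol% per alkene), KHSO5 (Oxone), K2CO3, Bu4NHSO4, MeCN–CH2(OMe)2–aq. Na2B4O7 buffer, 0 °C; then CSA (10 mol%), CH2Cl2, −20 → 0 °C
Reagents that add atoms: potassium peroxymonosulfate, [K+].[O-]S(=O)(=O)OO
Why: Shi asymmetric epoxidation should give both (S)-epoxides under catalyst control, and the free c4 hydroxyl then opens its epoxide in the acid-promoted 7-endo (Markovnikov, at the CMe2 carbon) mode, whereas the silylated b4 oxygen is a far poorer nucleophile and should leave the second epoxide intact.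

Step 15
Reactants: 23 ring-D oxepane
Product: 24 triacetate (acetates at b1, c1 and the ring-D CH–O carbon; b4 OTBS; ring-B epoxy chain)
Conditions: LiHMDS (4 equiv), THF, −78 °C; Ac2O, −78 → 0 °C
Reagents that add atoms: acetic anhydride, CC(=O)OC(C)=O
Why: Acylation of the preformed lithium alkoxides should acetylate the two hindered tertiary alcohols as well as the secondary one under non-acidic conditions that spare the epoxide and the silyl ether.

Step 16
Reactants: 24 triacetate
Product: 26 CNP0169816.2 (target), via desilylated hydroxy epoxide 25 (not isolated)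
Conditions: TBAF, AcOH, THF, 25 °C; then CSA (10 mol%), CH2Cl2, 0 °C
Reagents that add atoms: none
Why: Buffered fluoride desilylation frees the b4 hydroxyl, which should close ring A by the same acid-promoted 7-endo epoxide opening at the CMe2 carbon, releasing the single free secondary hydroxyl with the configuration set in step 14.

Compound list
1 | but-3-en-2-one (methyl vinyl ketone) | CC(=O)C=C | starting material
2 | rac-1-(oxiran-2-yl)ethan-1-one | CC(=O)C1CO1 | intermediate
3 | diethyl [(phenylsulfonyl)methyl]phosphonate | CCOP(=O)(CS(=O)(=O)c1ccccc1)OCC | starting material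
4 | rac-(E)-2-[1-(phenylsulfonyl)prop-1-en-2-yl]oxirane | C/C(=C\S(=O)(=O)c1ccccc1)C1CO1 | intermediate
5 | (R,E)-2-[1-(phenylsulfonyl)prop-1-en-2-yl]oxirane | C/C(=C\S(=O)(=O)c1ccccc1)[C@@H]1CO1 | intermediate
6 | oct-7-en-2-one | CC(=O)CCCCC=C | starting material
7 | lithium octa-1,7-dien-2-olate (kinetic enolate of 6) | C=C(O[Li])CCCCC=C | intermediate
8 | lithium alkoxide of (3S,1E)-3-hydroxy-2-methyl-1-(phenylsulfonyl)dodeca-1,11-dien-6-one | C=CCCCCC(=O)CC[C@H](O[Li])/C(C)=C/S(=O)(=O)c1ccccc1 | intermediate
9 | (2S,3S,4S)-4-hydroxy-3-methyl-2-(pent-4-en-1-yl)-3-[(phenylsulfonyl)methyl]cyclohexan-1-one | O=C1[C@@H](CCCC=C)[C@](C)(CS(=O)(=O)c2ccccc2)[C@@H](O)CC1 | intermediate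
10 | (2S,3S,4S)-4-[(tert-butyldimethylsilyl)oxy]-3-methyl-2-(pent-4-en-1-yl)-3-[(phenylsulfonyl)methyl]cyclohexan-1-one | O=C1[C@@H](CCCC=C)[C@](C)(CS(=O)(=O)c2ccccc2)[C@@H](O[Si](C)(C)C(C)(C)C)CC1 | intermediate
11 | (1R,2S,3S,4S)-4-[(tert-butyldimethylsilyl)oxy]-1,3-dimethyl-2-(pent-4-en-1-yl)-3-[(phenylsulfonyl)methyl]cyclohexan-1-ol | C[C@]1(O)[C@@H](CCCC=C)[C@](C)(CS(=O)(=O)c2ccccc2)[C@@H](O[Si](C)(C)C(C)(C)C)CC1 | intermediate
12 | (1R,2S,3S,4S)-4-[(tert-butyldimethylsilyl)oxy]-1,3-dimethyl-2-(4-oxopentyl)-3-[(phenylsulfonyl)methyl]cyclohexan-1-ol | C[C@]1(O)[C@@H](CCCC(C)=O)[C@](C)(CS(=O)(=O)c2ccccc2)[C@@H](O[Si](C)(C)C(C)(C)C)CC1 | intermediate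
13 | dilithium alkoxide enolate of 12 (b1 O–Li; terminal enolate of the methyl ketone) | C[C@]1(O[Li])[C@@H](CCCC(=C)O[Li])[C@](C)(CS(=O)(=O)c2ccccc2)[C@@H](O[Si](C)(C)C(C)(C)C)CC1 | intermediate
14 | ring-opened dilithium dialkoxide (12 extended at its methyl ketone CH3 by CH2–CH(OLi)–C(CH3)=CH–SO2Ph, E) | C[C@]1(O[Li])[C@@H](CCCC(=O)CC[C@H](O[Li])/C(C)=C/S(=O)(=O)c3ccccc3)[C@](C)(CS(=O)(=O)c2ccccc2)[C@@H](O[Si](C)(C)C(C)(C)C)CC1 | intermediate
15 | ring-B/ring-C keto diol: (1R,2S,3S,4S)-4-[(tert-butyldimethylsilyl)oxy]-2-{2-[(1S,2S,3S)-3-hydroxy-2-methyl-6-oxo-2-[(phenylsulfonyl)methyl]cyclohexyl]ethyl}-1,3-dimethyl-3-[(phenylsulfonyl)methyl]cyclohexan-1-ol | C[C@]1(O)[C@@H](CC[C@@H]2C(=O)CC[C@H](O)[C@@]2(C)CS(=O)(=O)c3ccccc3)[C@](C)(CS(=O)(=O)c4ccccc4)[C@@H](O[Si](C)(C)C(C)(C)C)CC1 | intermediate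
16 | methylene compound: 15 with the c1 C=O replaced by C=CH2 | C[C@]1(O)[C@@H](CC[C@@H]2C(=C)CC[C@H](O)[C@@]2(C)CS(=O)(=O)c3ccccc3)[C@](C)(CS(=O)(=O)c4ccccc4)[C@@H](O[Si](C)(C)C(C)(C)C)CC1 | intermediate
17 | spiro-epoxide: oxirane on c1 of 16, oxygen equatorial (anti to the axial c3 methyl) | C[C@]1(O)[C@@H](CC[C@@H]2[C@]3(CO3)CC[C@H](O)[C@@]2(C)CS(=O)(=O)c4ccccc4)[C@](C)(CS(=O)(=O)c5ccccc5)[C@@H](O[Si](C)(C)C(C)(C)C)CC1 | intermediate
18 | triol bis-sulfone: c1 with axial CH3 and equatorial OH; b1 with equatorial CH3 and axial OH; c4 OH; b4 OTBS; CH2SO2Ph on b3 and c3 | C[C@]1(O)[C@@H](CC[C@@H]2[C@@](C)(O)CC[C@H](O)[C@@]2(C)CS(=O)(=O)c3ccccc3)[C@](C)(CS(=O)(=O)c4ccccc4)[C@@H](O[Si](C)(C)C(C)(C)C)CC1 | intermediate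
19 | 1-bromo-3-methylbut-2-ene (prenyl bromide) | CC(C)=CCBr | starting material
20 | bis-prenylated bis-sulfone: 18 with both CH2SO2Ph groups as CH(SO2Ph)CH2CH=C(CH3)2 (epimeric at these carbons) | C[C@]1(O)[C@@H](CC[C@@H]2[C@@](C)(O)CC[C@H](O)[C@@]2(C)C(CC=C(C)C)S(=O)(=O)c3ccccc3)[C@](C)(C(CC=C(C)C)S(=O)(=O)c4ccccc4)[C@@H](O[Si](C)(C)C(C)(C)C)CC1 | intermediate
21 | diene triol: b3 and c3 each with axial CH3 and a 4-methylpent-3-en-1-yl chain | C[C@]1(O)[C@@H](CC[C@@H]2[C@@](C)(O)CC[C@H](O)[C@@]2(C)CCC=C(C)C)[C@](C)(CCC=C(C)C)[C@@H](O[Si](C)(C)C(C)(C)C)CC1 | intermediate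
22 | bis-epoxide: both chains of 21 ending in (S)-3,3-dimethyloxiran-2-yl | C[C@]1(O)[C@@H](CC[C@@H]2[C@@](C)(O)CC[C@H](O)[C@@]2(C)CC[C@@H]3OC3(C)C)[C@](C)(CC[C@@H]5OC5(C)C)[C@@H](O[Si](C)(C)C(C)(C)C)CC1 | intermediate
23 | ring-D oxepane: rings C/D trans-fused with free secondary OH in ring D and equatorial OH at c1; ring B with axial OH at b1, OTBS at b4 and the (S)-epoxy chain at b3 | C[C@]1(O)[C@@H](CC[C@@H]2[C@@](C)(O)CC[C@@H]3OC(C)(C)[C@@H](O)CC[C@@]23C)[C@](C)(CC[C@@H]5OC5(C)C)[C@@H](O[Si](C)(C)C(C)(C)C)CC1 | intermediate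
24 | triacetate: 23 with OAc at b1, c1 and the ring-D CH–O carbon | C[C@]1(OC(C)=O)[C@@H](CC[C@@H]2[C@@](C)(OC(C)=O)CC[C@@H]3OC(C)(C)[C@@H](OC(C)=O)CC[C@@]23C)[C@](C)(CC[C@@H]5OC5(C)C)[C@@H](O[Si](C)(C)C(C)(C)C)CC1 | intermediate
25 | hydroxy epoxide: 24 with the b4 silyl ether cleaved to OH | C[C@]1(OC(C)=O)[C@@H](CC[C@@H]2[C@@](C)(OC(C)=O)CC[C@@H]3OC(C)(C)[C@@H](OC(C)=O)CC[C@@]23C)[C@](C)(CC[C@@H]5OC5(C)C)[C@@H](O)CC1 | intermediate
26 | CNP0169816.2 (rings A–D; free OH in ring A; OAc at b1 axial, at c1 equatorial and in ring D) | CC(=O)O[C@H]1CC[C@]2(C)[C@H](CC[C@](C)(OC(C)=O)[C@H]2CC[C@H]2[C@]3(C)CC[C@H](O)C(C)(C)O[C@H]3CC[C@@]2(C)OC(C)=O)OC1(C)C | target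

Total step count: 16. Longest linear sequence: 16 steps (1 → 26; compound 5 enters twice, in steps 4 and 8).

Steps most likely to fail

1. Step 4. The enolate may act as a base towards the vinyl sulfone instead of opening the epoxide, the liberated γ-hydroxy vinyl sulfone may isomerise to a γ-keto sulfone before ring closure, or the facial selectivity at the quaternary centre may be poor. Fallback (the two bonds are made one after the other by known enolate alkylation and intramolecular Michael addition, with the oxygen protected throughout): it sets out from 5 and 6. LiI and AcOH in THF open 5 at the CH2 terminus to the iodohydrin (R,E)-1-iodo-3-methyl-4-(phenylsulfonyl)but-3-en-2-ol F1; TBSOTf and 2,6-lutidine give its tert-butyldimethylsilyl ether F2. The kinetic enolate of 6 (LDA, THF–DMPU, −78 → −20 °C) is alkylated by F2 to the silylated keto vinyl sulfone F3. t-BuOK in t-BuOH–THF then closes ring B; with the bulky silyloxy group equatorial and anti to the forming bond, this should give 10 directly, where the route is rejoined.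

2. Step 8. The same processes as in step 4 may occur, made worse by the extra alkoxide and by the more hindered, more valuable ketone. Fallback (again stepwise and known, with a silyl group that can be removed beside the tert-butyldimethylsilyl ether): it sets out from 12 and from iodohydrin F1. TESCl and imidazole convert F1 into the triethylsilyl ether F4. Dianion 13 (LDA, 2.1 equiv, THF–DMPU) is alkylated by F4 to the open-chain keto vinyl sulfone F5. t-BuOK in t-BuOH–THF closes ring C to the triethylsilyl-protected ring-C ketone F6. PPTS in MeOH removes only the triethylsilyl group and gives 15, where the route is rejoined.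

3. Step 16 (the same ring closure is first met in step 14). The freed hydroxyl may attack the secondary epoxide carbon (6-exo) instead of the CMe2 carbon, an acetyl group may migrate to the liberated hydroxyl, or desilylation at the hindered position may stall. Fallback (the O–CMe2 bond is made by a Markovnikov hydroalkoxylation in which only the tertiary carbon can accept oxygen): it sets out from 24. TMSOTf and 2,6-lutidine, then DBU, isomerise the epoxide to the allylic trimethylsilyl ether F7 (chain end CH(OSiMe3)–C(CH3)=CH2, the C–O stereocentre untouched). TBAF and AcOH remove both silyl groups to give the allylic alcohol diol F8. Co(salen) (cat.), N-fluoro-2,4,6-trimethylpyridinium tetrafluoroborate and PhSiH3 in PhCF3 then effect hydrogen-atom-transfer hydroalkoxylation of the 1,1-disubstituted alkene by the b4 hydroxyl, closing ring A and giving 26.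

Further compounds
F1 | step 4 | (R,E)-1-iodo-3-methyl-4-(phenylsulfonyl)but-3-en-2-ol | C/C(=C\S(=O)(=O)c1ccccc1)[C@@H](O)CI
F2 | step 4 | tert-butyldimethylsilyl ether of F1 | C/C(=C\S(=O)(=O)c1ccccc1)[C@@H](O[Si](C)(C)C(C)(C)C)CI
F3 | step 4 | (3S,1E)-3-[(tert-butyldimethylsilyl)oxy]-2-methyl-1-(phenylsulfonyl)dodeca-1,11-dien-6-one | C=CCCCCC(=O)CC[C@H](O[Si](C)(C)C(C)(C)C)/C(C)=C/S(=O)(=O)c1ccccc1
F4 | step 8 | triethylsilyl ether of F1 | C/C(=C\S(=O)(=O)c1ccccc1)[C@@H](O[Si](CC)(CC)CC)CI
F5 | step 8 | open-chain keto vinyl sulfone: 12 extended at its methyl ketone CH3 by CH2–CH(OSiEt3)–C(CH3)=CH–SO2Ph (E) | C[C@]1(O)[C@@H](CCCC(=O)CC[C@H](O[Si](CC)(CC)CC)/C(C)=C/S(=O)(=O)c3ccccc3)[C@](C)(CS(=O)(=O)c2ccccc2)[C@@H](O[Si](C)(C)C(C)(C)C)CC1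
F6 | step 8 | triethylsilyl ether of 15 at the c4 oxygen | C[C@]1(O)[C@@H](CC[C@@H]2C(=O)CC[C@H](O[Si](CC)(CC)CC)[C@@]2(C)CS(=O)(=O)c3ccccc3)[C@](C)(CS(=O)(=O)c4ccccc4)[C@@H](O[Si](C)(C)C(C)(C)C)CC1
F7 | step 16 | allylic trimethylsilyl ether: 24 with the epoxy chain end as (S)-CH(OSiMe3)–C(CH3)=CH2 | C[C@]1(OC(C)=O)[C@@H](CC[C@@H]2[C@@](C)(OC(C)=O)CC[C@@H]3OC(C)(C)[C@@H](OC(C)=O)CC[C@@]23C)[C@](C)(CC[C@H](O[Si](C)(C)C)C(C)=C)[C@@H](O[Si](C)(C)C(C)(C)C)CC1
F8 | step 16 | allylic alcohol diol: F7 with both silyl groups removed | C[C@]1(OC(C)=O)[C@@H](CC[C@@H]2[C@@](C)(OC(C)=O)CC[C@@H]3OC(C)(C)[C@@H](OC(C)=O)CC[C@@]23C)[C@](C)(CC[C@H](O)C(C)=C)[C@@H](O)CC1
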